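The time of reading is what we must choose for the next two flasks, in which X dissolves to D, D + G gives Q, D + Q gives E, and Q goes to J and back.

in all of them: X 0.10 M
- theta: G 0.14 M; temperature 0 °C; run made earlier
- eta: G 0.39 M; temperature 15 °C; run made earlier
- gamma: G 0.95 M; temperature 0 °C; run made earlier
- south-east: G 0.180 M; at 25 °C until 8.0 d, from then on at 5 °C; time 25 d
- north-west: G 0.800 M; at 5 °C throughout; time 8.0 d

| run | time / d | Q / % | X / % |
|---|---|---|---|
| theta | 4.00 | 3.6 | 64.9 |
| theta | 8.00 | 10.7 | 53.9 |
| theta | 15.0 | 12.0 | 41.2 |
| theta | 30.0 | 15.6 | 12.2 |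
| theta | 60.0 | 11.9 | 0 |
| eta | 6.00 | 25.3 | 29.2 |
| eta | 12.0 | 35.1 | 2.3 |
| eta | 15.0 | 34.3 | 0.8 |
| eta | 25.0 | 34.0 | 0 |
| eta | 30.0 | 35.4 | 0 |
| gamma | 6.00 | 32.4 | 37.0 |
| gamma | 15.0 | 44.7 | 0 |
| gamma | 30.0 | 17.8 | 0 |
| gamma | 40.0 | 11.1 | 0 |
| gamma | 60.0 | 10.7 | 0 |

(each reading ± 1 percentage point)

- a species is counted by the X in it: one E counts as two
- given per volume of solution although it is solid: X
- candidate steps: X <-> D; D + G -> Q; D + Q -> E; Q <-> J
- at the start none of X is in solution
- what has only dissolved of X counts as not reacted

- which one finishes higher in amount of Q, in percent of the X charged ("neither" within 2 percentage points) (south-east / north-west / neither)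
- amount of Q at the end, in percent of the X charged, south-east
- amount of Q at the end, in percent of the X charged, north-west

1. In gamma, with [G] at 0.95 M and 0 °C, Q reads 44.7% at 15.0 d and 17.8% at 30.0 d, and ends flat near 10.7%. We call Q above that flat level its excess. Its fall gives a turnover time (relaxation time), 9.58 d, the time in which the excess drops to 0.368 of itself. This is a reading and carries the scatter.

2. In eta, at 15 °C, Q already reads 35.1% at 12.0 d and 35.4% at 30.0 d. We therefore take warmth to shorten the turnover time, and we treat the counts below as low.

3. South-east spends 17.0 d cold, which is 1.78 turnovers, so 0.169 of the excess remains. Starting from eta's flat level and falling towards gamma's, our own figure is 14.9%.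

4. North-west gets 0.835 turnovers, fewer than one and fewer than south-east. We place it between gamma's 32.4% and 44.7%.

5. Our decision is to charge north-west for Q and keep its reading at 8.0 d, where our count gives it fewer turnovers than south-east.

The forecast says north-west, with 18% for south-east, above our figure, and 38% for north-west, which it calls “still rising and before crystallisation takes hold”.

The flasks give 14.0% for south-east and 37.6% for north-west, so north-west finishes higher.

    X ⇌ D, rate k1*(cs1 - [D]) while solid is left; crystals form when [D] > cs1 (solubility = 37.0 mM, k = 0.0210 h⁻¹)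
    D + G → Q (k = 0.200 M⁻¹ h⁻¹, Ea = 63.0 kJ mol⁻¹)
    D + Q → E (k = 0.140 M⁻¹ h⁻¹, Ea = 67.0 kJ mol⁻¹)
    Q ⇌ J (K = 0.570, k = 0.120 h⁻¹, Ea = 90.0 kJ mol⁻¹, ΔH = −76.0 kJ mol⁻¹)
    (constants at 25 °C)

We measure the excess in south-east against 12.8%, its Q at 250 d. At the cooling the excess stood at 28 percentage points. By 25 d a share of 0.0438 remained, less than the count gave. The neighbour is the same flask read at 10 d, which is 0.209 turnovers after the cooling, so the count leaves 0.811 of the excess. That flask holds Q at 30.5%, a share of 0.635.

All runs were generated by integration for substances that don't exist; scatter was added.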